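A direct plan would hydrogenate 5,7-dihydroxy-4-phenylcoumarin A1 enantioselectively to the (4R)-dihydrocoumarin A2, add its 7-OH to ethyl 3-(4-methoxyphenyl)propiolate A3, close ring C by Friedel–Crafts acylation of the aryl enol ether A4, open the lactone and cleave the methyl ether. Its weakest steps would be:
- the asymmetric hydrogenation of an unprotected 4-arylcoumarin, which would be without precedent yet would set the only stereocentre;
- the phenol addition to the ynoate, where 7-OH would have to win over the unchelated 5-OH, whose adduct could only close to the 8-substituted flavone;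
- the final O-demethylation, which would be a step of pure deprotection with a strong Lewis acid on the hydroxy acid.

**Strategy.** The route starts from the finished flavone and rests on the C6–C(benzylic) bond: a chiral carbene catalyst joins 3-phenylpropynal to the C5–OH/C6–H edge of 7,4′-di-O-benzylapigenin. In one operation the key step forms that bond at an unfunctionalised C–H, sets the only stereocentre and delivers the acid oxidation level, as a lactone on O5. The feature exploited is that, with O7 blocked, O5 is the only free hydroxyl of ring A and C6 its only open ortho carbon, so the 6-position follows from the tether. No coumarin hydrogenation, no choice between two phenols and no ring C closure remain; neutral hydrogenolysis replaces the Lewis-acid demethylation.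

Key step: step 2

Assumption: the sense of induction of the aminoindanol-derived triazolylidene on this substrate cannot be predicted with certainty, so the antipode that gives the (4R)-lactone would be chosen (both are available from the two enantiomers of cis-1-amino-2-indanol). Apigenin, benzyl bromide and 3-phenylprop-2-ynal are taken as commercial.

Step 1
Reactants: 1 apigenin (5,7-dihydroxy-2-(4-hydroxyphenyl)-4H-chromen-4-one)
Product: 2 7-(benzyloxy)-2-[4-(benzyloxy)phenyl]-5-hydroxy-4H-chromen-4-one (7,4′-di-O-benzylapigenin)
Conditions: BnBr (2.2 equiv), K2CO3 (2.5 equiv), DMF, 23 °C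
Reagents that add atoms: benzyl bromide, BrCc1ccccc1
Why: Williamson ether synthesis, in which the 7- and 4′-phenoxides are alkylated while the 5-OH, held in a hydrogen bond to the C4 carbonyl, is much less acidic and nucleophilic and should stay free.

Step 2
Reactants: 2 7-(benzyloxy)-2-[4-(benzyloxy)phenyl]-5-hydroxy-4H-chromen-4-one; 3 3-phenylprop-2-ynal (1.5 equiv, added slowly)
Product: 4 (4R)-5-(benzyloxy)-8-[4-(benzyloxy)phenyl]-4-phenyl-3,4-dihydro-2H,10H-pyrano[2,3-f]chromene-2,10-dione
Conditions: chiral N-mesityl triazolium chloride from cis-1-amino-2-indanol (indeno[2,1-b]triazolo[4,3-d][1,4]oxazinium type, 10 mol%, antipode giving 4R), i-Pr2NEt (20 mol%), 4 Å MS, toluene, 40 °C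
Reagents that add atoms: none
Why: Proposed new method: enantioselective carbene-catalysed annulation of an ynal onto the C5–OH/C6–H edge of a 5-hydroxyflavone, not yet shown for hydrogen-bonded ortho-acylphenols; the carbene adds to the ynal, internal redox protonation gives the (E)-cinnamoyl azolium, O5 of 2 adds to its carbonyl, and the adduct undergoes a [3,3] shift of Coates–Claisen type (six-membered transition state C6=C5–O–C–Cα=Cβ) that forms the C6–Cβ bond, after which tautomerisation restores ring A and leaves a saturated acyl azolium. The closest known reaction type is the triazolylidene-catalysed annulation of ynals and enals with kojic acids, 1,3-dicarbonyl compounds and naphthols to 4-aryl-3,4-dihydropyranones. The only ring closed is the six-membered lactone, by attack of O5 on the acyl azolium (6-exo-trig acyl substitution), which also releases the catalyst. The single new stereocentre, the benzylic carbon (4R in 4), is set in the C–C bond-forming step by the aminoindanol backbone of the catalyst, which blocks one face of the β-carbon of the acyl azolium. The step needs C6 over C8 selectivity, and the substrate secures it: with O7 and O4′ benzylated, O5 is the only free hydroxyl, C6 is its only unsubstituted ortho carbon (C4a is quaternary), and an adduct at C8 would have no hydroxyl within reach to release the catalyst. O-acylation without rearrangement should be a reversible side channel, because the carbene can re-activate aryl esters.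

Step 3
Reactants: 4 (4R)-5-(benzyloxy)-8-[4-(benzyloxy)phenyl]-4-phenyl-3,4-dihydro-2H,10H-pyrano[2,3-f]chromene-2,10-dione
Product: 5 (3R)-3-{7-(benzyloxy)-2-[4-(benzyloxy)phenyl]-5-hydroxy-4-oxo-4H-chromen-6-yl}-3-phenylpropanoic acid
Conditions: LiOH (3 equiv), THF/H2O 3:1, 0 → 23 °C; then 1 M HCl to pH 3–4, 0 °C
Reagents that add atoms: lithium hydroxide, [Li+].[OH-]
Why: Saponification of an aryl lactone, in which hydroxide opens the activated phenolic ester under mild conditions while the benzyl ethers, the flavone and the non-acidic benzylic C–H stereocentre are inert, and cold acidification should give the open acid because the hydrogen-bonded 5-OH relactonises only slowly.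

Step 4
Reactants: 5 (3R)-3-{7-(benzyloxy)-2-[4-(benzyloxy)phenyl]-5-hydroxy-4-oxo-4H-chromen-6-yl}-3-phenylpropanoic acid
Product: 6 (3R)-3-[5,7-dihydroxy-2-(4-hydroxyphenyl)-4-oxo-4H-chromen-6-yl]-3-phenylpropanoic acid
Conditions: H2 (1 atm), 10% Pd/C, THF/EtOAc 1:1, 23 °C; stopped after uptake of 2 equiv H2
Reagents that add atoms: none
Why: Catalytic hydrogenolysis of the two aryl benzyl ethers under neutral conditions, in which the diarylmethine carbon carries no heteroatom and is not cleaved, the conjugated C2=C3 bond of ring C is reduced far more slowly than O-benzyl groups are removed, and the stereocentre is untouched.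

**Compound list**
1 | apigenin, 5,7-dihydroxy-2-(4-hydroxyphenyl)-4H-chromen-4-one | O=c1cc(-c2ccc(O)cc2)oc2cc(O)cc(O)c12 | starting material
2 | 7-(benzyloxy)-2-[4-(benzyloxy)phenyl]-5-hydroxy-4H-chromen-4-one | O=c1cc(-c2ccc(OCc3ccccc3)cc2)oc2cc(OCc3ccccc3)cc(O)c12 | intermediate
3 | 3-phenylprop-2-ynal | O=CC#Cc1ccccc1 | starting material
4 | (4R)-5-(benzyloxy)-8-[4-(benzyloxy)phenyl]-4-phenyl-3,4-dihydro-2H,10H-pyrano[2,3-f]chromene-2,10-dione | O=C1C[C@H](c2ccccc2)c2c(OCc3ccccc3)cc3oc(-c4ccc(OCc5ccccc5)cc4)cc(=O)c3c2O1 | intermediate
5 | (3R)-3-{7-(benzyloxy)-2-[4-(benzyloxy)phenyl]-5-hydroxy-4-oxo-4H-chromen-6-yl}-3-phenylpropanoic acid | O=C(O)C[C@H](c1ccccc1)c1c(OCc2ccccc2)cc2oc(-c3ccc(OCc4ccccc4)cc3)cc(=O)c2c1O | intermediate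
6 | (3R)-3-[5,7-dihydroxy-2-(4-hydroxyphenyl)-4-oxo-4H-chromen-6-yl]-3-phenylpropanoic acid | O=C(O)C[C@H](c1ccccc1)c1c(O)cc2oc(-c3ccc(O)cc3)cc(=O)c2c1O | target

Total step count: 4. Longest linear sequence: 4 steps (1 → 2 → 4 → 5 → 6).

**Steps most likely to fail**

1. Step 2 (proposed new method). Acyl transfer to O5 could stop at the ester stage without the [3,3] shift, the amine base could divert the phenol into oxa-Michael addition to the ynal, or facial selectivity could be poor on this untested substrate class. The fallback uses known chemistry and sets out from 2. Iodination ortho to the free 5-OH with benzyltrimethylammonium dichloroiodate (BnMe3N+ ICl2−), CaCO3, CH2Cl2/MeOH would give 7-(benzyloxy)-2-[4-(benzyloxy)phenyl]-5-hydroxy-6-iodo-4H-chromen-4-one F1. A Heck reaction with methyl acrylate (Pd(OAc)2, P(o-tol)3, Et3N, DMF, 90 °C) would give methyl (2E)-3-{7-(benzyloxy)-2-[4-(benzyloxy)phenyl]-5-hydroxy-4-oxo-4H-chromen-6-yl}prop-2-enoate F2. Rhodium-catalysed asymmetric 1,4-addition of phenylboronic acid (Hayashi–Miyaura reaction; Rh(acac)(C2H4)2, the BINAP antipode giving 3R, dioxane/H2O, 100 °C) would give methyl (3R)-3-{7-(benzyloxy)-2-[4-(benzyloxy)phenyl]-5-hydroxy-4-oxo-4H-chromen-6-yl}-3-phenylpropanoate F3. Saponification with LiOH as in step 3 would come back to the route at 5.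

2. Step 4. Partial saturation of the C2=C3 bond of ring C, or stalling of the cleavage of the hindered 7-O-benzyl group, could occur under hydrogenation. The fallback sets out from 5 and replaces reduction by Lewis-acid dealkylation: BCl3 with pentamethylbenzene as cation scavenger, CH2Cl2, −78 °C, then cold aqueous work-up, would come back to the route at 6 without any new intermediate.

3. Step 3. The lactone could close again during acidification and concentration, so that the open acid would not be carried forward cleanly. The fallback sets out from 4 and reverses the order of the last two operations: hydrogenolysis of 4 (H2, Pd/C, THF) would give the storable lactone (4R)-5-hydroxy-8-(4-hydroxyphenyl)-4-phenyl-3,4-dihydro-2H,10H-pyrano[2,3-f]chromene-2,10-dione F4. Ring opening with LiOH in degassed THF/H2O under argon and cold acidification as the very last operation would come back to the route at 6.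

**Further compounds**
F1 | step 2 | 7-(benzyloxy)-2-[4-(benzyloxy)phenyl]-5-hydroxy-6-iodo-4H-chromen-4-one | O=c1cc(-c2ccc(OCc3ccccc3)cc2)oc2cc(OCc3ccccc3)c(I)c(O)c12
F2 | step 2 | methyl (2E)-3-{7-(benzyloxy)-2-[4-(benzyloxy)phenyl]-5-hydroxy-4-oxo-4H-chromen-6-yl}prop-2-enoate | COC(=O)/C=C/c1c(OCc2ccccc2)cc2oc(-c3ccc(OCc4ccccc4)cc3)cc(=O)c2c1O
F3 | step 2 | methyl (3R)-3-{7-(benzyloxy)-2-[4-(benzyloxy)phenyl]-5-hydroxy-4-oxo-4H-chromen-6-yl}-3-phenylpropanoate | COC(=O)C[C@H](c1ccccc1)c1c(OCc2ccccc2)cc2oc(-c3ccc(OCc4ccccc4)cc3)cc(=O)c2c1O
F4 | step 3 | (4R)-5-hydroxy-8-(4-hydroxyphenyl)-4-phenyl-3,4-dihydro-2H,10H-pyrano[2,3-f]chromene-2,10-dione | O=C1C[C@H](c2ccccc2)c2c(O)cc3oc(-c4ccc(O)cc4)cc(=O)c3c2O1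
F0 | step 4 | none | none
A1 | direct plan | 5,7-dihydroxy-4-phenyl-2H-chromen-2-one | O=c1cc(-c2ccccc2)c2c(O)cc(O)cc2o1
A2 | direct plan | (4R)-5,7-dihydroxy-4-phenyl-3,4-dihydro-2H-chromen-2-one | O=C1C[C@H](c2ccccc2)c2c(O)cc(O)cc2O1
A3 | direct plan | ethyl 3-(4-methoxyphenyl)prop-2-ynoate | CCOC(=O)C#Cc1ccc(OC)cc1
A4 | direct plan | ethyl (2Z)-3-{[(4R)-5-hydroxy-2-oxo-4-phenyl-3,4-dihydro-2H-chromen-7-yl]oxy}-3-(4-methoxyphenyl)prop-2-enoate | CCOC(=O)/C=C(\Oc1cc(O)c2[C@@H](c3ccccc3)CC(=O)Oc2c1)c1ccc(OC)cc1
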